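The cedar flask held a small charge of racemization catalyst, 17 µM, and the oak run held twice that; otherwise the two recipes match, and the cedar flask is the one asked about.

| flask | left-handed substrate | right-handed substrate | coupling partner | free catalyst | racemization catalyst | added ligand | impurity | remark | time |
|---|---|---|---|---|---|---|---|---|---|
| cedar | 20 mM | 20 mM | 60 mM | 1 mM | 17 µM | 49 µM | 0.14 mM | the very flask that is asked about, followed so far |  |
| oak | 20 mM | 20 mM | 60 mM | 1 mM | 34 µM | 49 µM | 0.14 mM | run made earlier |  |
| flask | 20 mM | 20 mM | 60.0 mM | 1.0 mM | 17 µM | 49 µM | 0.14 mM |  | 50 min |

| run | time / min | left-handed product / % | right-handed product / % |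
|---|---|---|---|
| cedar | 2.50 | 6 | 1 |
| cedar | 5.00 | 9 | 3 |
| cedar | 8.00 | 11 | 4 |
| cedar | 10.0 | 11 | 6 |
| cedar | 12.0 | 14 | 3 |
| cedar | 15.0 | 17 | 10 |
| oak | 6.00 | 9 | 3 |
| oak | 12.0 | 15 | 6 |
| oak | 20.0 | 20 | 10 |
| oak | 25.0 | 20 | 15 |
| oak | 30.0 | 25 | 21 |
| oak | 40.0 | 29 | 24 |

(readings scatter by 1.5 percentage points)

* excess of left-handed product over right-handed product in the product at 5.0 min
* excess of left-handed product over right-handed product in the product at 50 min
* part of the left-handed substrate and right-handed substrate charged together that has reacted at 50 min

- free catalyst is single-handed; left-handed substrate and right-handed substrate are mirror images of each other, charged as a racemate, each of them at the stated concentration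
- an excess is the difference of the two amounts in percent of their sum
- an excess is below zero if the other one leads

The bench rule says that a single-handed catalyst stamps its excess on the product and that the excess stays. Applied to the first cedar reading, it promised 71.4% at both asked times. But the last oak reading shows 9.43%, so I took it that something wears the difference D between the two products away. I assumed that every product is born left-handed and balanced D: it gains the total product made and loses a constant share of itself each minute. Summing D over the oak readings gave 0.197 min⁻¹, which I call λ, the erosion rate: the share of the difference between the two products lost each minute. The cedar readings gave 0.212 min⁻¹, so I did not let λ follow the racemization catalyst.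

The rule's border is the ratio λt: 0.985 at 5.0 min, 9.85 at 50 min. At a steady making rate the excess is (1 − exp(−λt))/(λt), which gave me 63.6% early. Late, oak's total product, taken as first order, gave 0.0189 min⁻¹; I carried that constant over to the cedar flask, and my estimate there was 61.1% reacted at 50 min. That constant is slower than λ, so D should sit near making rate over λ, an excess of 6.11%. Putting that back, a D that falls with the making rate needs a factor 1.10, and the second round gave 6.70%.

The forecast stood at 47%, 23% and 60%, in the order asked, with the remark “The mechanism is uncertain, so the range is wide.” The simulated cedar flask gave an excess of 58.5% at 5.0 min and of 4.54% at 50 min, with 55.9% reacted at 50 min.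

    racemization catalyst + added ligand ⇌ idle complex (K = 1.90 × 10⁶ M⁻¹, k = 45.0 M⁻¹ s⁻¹)
    free catalyst + impurity → spent catalyst (k = 670 M⁻¹ s⁻¹)
    coupling partner + free catalyst + left-handed substrate → free catalyst + left-handed product (k = 15.0 M⁻² s⁻¹)
    coupling partner + free catalyst + right-handed substrate → free catalyst + right-handed product (k = 0.190 M⁻² s⁻¹)
    left-handed product ⇌ right-handed product (k = 0.00180 s⁻¹)
    left-handed substrate + racemization catalyst ⇌ right-handed substrate + racemization catalyst, rate k6*[racemization catalyst]*[left-handed substrate] forward; the back reaction follows from the equilibrium constant (k = 720 M⁻¹ s⁻¹)

In the cedar flask the excess at 50 min stood as low as 4.54% because of the step between the two products: the same run without that step ends at 97.1%. At my λ the cedar run lasted 9.85 erosion times. In a neighbour flask charged like it but with 1.7 mM of free catalyst, I scaled my constant by what the impurity leaves of c(free catalyst), to 0.0342 min⁻¹, and the same λ and two rounds gave 4.50%. That neighbour flask computed 3.16%.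

The runs were generated by integration for substances that don't exist, noise included.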